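The runs are calculated with made-up constants; scatter was added.

- A flattening curve is easily read as J running out, but at 5.4 h the grey run still holds 40.6% of its charged J.

| setting | grey | teal | ochre | red | violet |
|---|---|---|---|---|---|
| J | 120 mM | 72.0 mM | 180 mM | 120 mM | 120 mM |
| E | 240 mM | 192 mM | 240 mM | 360 mM | 240 mM |
| X | 6.00 mM | 6.00 mM | 6.00 mM | 6.00 mM | 6.00 mM |
| Q |  |  |  |  | 36.0 mM |
| time |  |  |  |  | 5.4 h |

| run | time / h | [Q] / mM |
|---|---|---|
| grey run | 0.22 | 10.7 |
| grey run | 0.37 | 17.0 |
| grey run | 0.63 | 24.6 |
| grey run | 1.1 | 39.5 |
| grey run | 1.8 | 49.3 |
| grey run | 3.2 | 60.5 |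
| grey run | 5.4 | 71.3 |
| teal run | 0.22 | 6.4 |
| teal run | 0.37 | 8.6 |
| teal run | 0.63 | 14.2 |
| teal run | 1.1 | 20.5 |
| teal run | 1.8 | 25.4 |
| teal run | 3.2 | 33.7 |
| teal run | 5.4 | 38.0 |
| ochre run | 0.22 | 14.5 |
| ochre run | 0.37 | 25.5 |
| ochre run | 0.63 | 36.6 |
| ochre run | 1.1 | 54.8 |
| ochre run | 1.8 | 70.7 |
| ochre run | 3.2 | 88.4 |
| ochre run | 5.4 | 96.0 |
| red run | 0.22 | 15.9 |
| red run | 0.37 | 24.5 |
| red run | 0.63 | 35.8 |
| red run | 1.1 | 52.0 |
| red run | 1.8 | 65.8 |
| red run | 3.2 | 81.4 |
| red run | 5.4 | 89.4 |

(readings scatter by 1 mM)

- how the opening rate goes with [E] round the charge of the grey run: the exponent of the rate at two percent of J gone to Q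
- how the opening rate goes with [J] round the charge of the grey run: the exponent of the rate at two percent of J gone to Q (one fixed amount of Q, the same in the runs compared)
- the teal run starts with 48.0 mM less of J and of E than the grey run, and with no Q. Compared where both hold the same amount of J, once fifteen percent of what the teal run was charged with has turned into Q, is the teal run faster, slower or alike (within a tenth)?
- Q in the violet run at 5.4 h, as a share of the J charged

- Overall: J + E -> Q, with X as catalyst.
- Constant volume, constant temperature.
- "The second partner" is E.
- An order is taken over about fifteen percent of the charge, up and down.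
- A share of Q counts the Q that was charged too.

- The violet share has two parts. The Q charged counts one for one, 30.0% of the J, and is exact, so the part to get right is the share of J turned in the flask.
- With E steady and the rate going with J, the logarithm of the fraction of J left falls in a straight line. Call its slope the pace (a pseudo-first-order constant). At the second reading the grey run gives 0.413 h⁻¹, and the ochre run, with more J, reads about the same, 0.413 h⁻¹.
- Divide the logarithm at the last reading by the pace and you have the working time, the hours at opening pace that the whole run is worth: 2.18 h in the grey run, out of 5.4 h on the clock.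
- The pace itself hardly matters for violet. It has the charged J and E of the grey run, so the pace cancels and its scatter goes with it. The reading at 5.4 h matters little too, since its scatter moves the share by 0.83 percentage points.
- The working time matters most, if charged Q shortens it. The teal run reads 2.18 h and the red run 2.21 h, with 38.0 mM and 89.4 mM of Q at the end. The ochre run reads shorter than any of them, 1.85 h, and that length would cost violet 6.1 points.
- The red run holds nearly as much Q as the ochre run and keeps its working time, so I take the grey value for violet. My reckoning is 89.4%.
- The forecast gives orders of 0.9 in E and 0.9 in J, the teal run faster, and 89% for violet, arguing: “It tracks time, not Q”.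
- The flask gives orders of 1.0 and 1.0, the teal run faster by a factor of 2.3, and 88.0% for violet.

    2 X ⇌ X2, settled at all times (4500 L mol⁻¹)
    X2 + J + E → Q + X2 (403.2 L² mol⁻² h⁻¹)
    E → Gy (0.3251 h⁻¹)
    J + E → Q (0.8316 L mol⁻¹ h⁻¹)

- From the start, J and E turned to Q by two steps side by side, through X2 and without catalyst, while E went to Gy by itself with a mean life of 3.08 h. Over 5.4 h the fraction of E surviving that loss is 17.3%, and Q kept forming from the J still there. Violet's Q made leaves 42.0% of its J, a working time of 2.10 h, against the 2.18 h read off the scattered readings of the grey run. The teal run needs 2.02 h of working time for half its J, less than its 2.18 h, and it got there at 4.00 h.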